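Everything rests on removing both C5–O bonds at once, which turns the target into a 5,5''-dideoxy biflavone ether. The feature exploited is the C4 carbonyl oxygen of each pyranone ring C, which lies peri to exactly one ring A hydrogen, C5–H. A single ruthenium-catalysed, carbonyl-directed C–H oxygenation should therefore install both chelated 5-hydroxyls in one operation, closing no ring. Its precursor is the biflavone in which oxygen links C4' of a 7-pivaloyloxyflavone to C6 of a 7-pivaloyloxy-4'-methoxyflavone; without the 5-oxygens its two rings A are resorcinol-derived, so the diaryl ether comes from an unhindered phenol and each pyranone can close in one direction only.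

Key step: step 9

Remarks on the chemistry:
- The target has no stereocentre. The only stereo-elements on the way are the E-alkenes of the two chalcones and the racemic flavanone intermediates, and all of them vanish on aromatisation.
- The formyl group of the diaryl ether is turned into the first flavone before the acetyl group is introduced. No intermediate therefore carries an aryl aldehyde together with a methyl ketone (self-condensation), and no free aldehyde meets an electron-rich arene under Lewis acid.
- Every methyl ether that has to go is cleaved in step 5, before the anisyl ring with the one methoxy group of the target is brought in.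
- 2'-Hydroxy-4'-methoxyacetophenone is chosen over 2',4'-dihydroxyacetophenone for the first condensation. Its methyl ether gives a clean aldol step and costs nothing, because it leaves in step 5.
- Pivalates are kept on both 7-oxygens for the key step. They are stable in hot CF3CO2H, electron-withdrawing, poor directing groups, and cleaved by mild hydroxide.

Step 1
Reactants: 1 2,4-dimethoxyphenol; 2 4-fluorobenzaldehyde
Product: 3 4-(2,4-dimethoxyphenoxy)benzaldehyde
Conditions: K2CO3, DMF, 120 °C, N2
Reagents that add atoms: none
Why: Nucleophilic aromatic substitution (addition–elimination): the unhindered phenoxide of 1 should displace fluoride para to the formyl group through a Meisenheimer adduct, the standard way to a 4-aryloxybenzaldehyde.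

Step 2
Reactants: 3 4-(2,4-dimethoxyphenoxy)benzaldehyde; 4 2'-hydroxy-4'-methoxyacetophenone
Product: 5 (E)-3-[4-(2,4-dimethoxyphenoxy)phenyl]-1-(2-hydroxy-4-methoxyphenyl)prop-2-en-1-one
Conditions: KOH (aq. 50 %), EtOH, rt; then HCl (aq)
Reagents that add atoms: none
Why: Claisen–Schmidt (crossed aldol) condensation: 3 cannot enolise and 4 has a single methyl ketone whose only free phenol is the chelated 2'-hydroxyl, so the enolate should add cleanly and E1cB dehydration should give the conjugated E-enone; no stereocentre is formed.

Step 3
Reactants: 5 (E)-3-[4-(2,4-dimethoxyphenoxy)phenyl]-1-(2-hydroxy-4-methoxyphenyl)prop-2-en-1-one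
Product: 7 2-[4-(2,4-dimethoxyphenoxy)phenyl]-7-methoxy-4H-chromen-4-one, via flavanone 6 (not isolated)
Conditions: I2 (10 mol %), DMSO, 130 °C
Reagents that add atoms: none
Why: Iodine-catalysed oxidative cyclisation in DMSO: 6-endo oxa-Michael addition of the 2'-hydroxyl gives racemic flavanone 6, whose α-iodination and loss of HI aromatise ring C while DMSO reoxidises HI to I2; keeping iodine catalytic limits electrophilic iodination of the dimethoxyphenoxy ring, and the transient C2 stereocentre is erased.

Step 4
Reactants: 7 2-[4-(2,4-dimethoxyphenoxy)phenyl]-7-methoxy-4H-chromen-4-one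
Product: 8 2-[4-(5-acetyl-2,4-dimethoxyphenoxy)phenyl]-7-methoxy-4H-chromen-4-one
Conditions: AcCl, AlCl3, CH2Cl2, 0 °C → rt; then ice/HCl (aq)
Reagents that add atoms: acetyl chloride, CC(=O)Cl
Why: Friedel–Crafts acylation: on the pendant ring only the carbon para to one methoxy and ortho to the other is doubly activated and unhindered (the carbon between the two methoxy groups is blocked, the one next to the aryloxy oxygen is meta to both), while the chromone and its ring B are deactivated by AlCl3 bound at the C4 carbonyl; any loss of the methyl ortho to the new acetyl is harmless because step 5 removes it anyway.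

Step 5
Reactants: 8 2-[4-(5-acetyl-2,4-dimethoxyphenoxy)phenyl]-7-methoxy-4H-chromen-4-one
Product: 9 2-[4-(5-acetyl-2,4-dihydroxyphenoxy)phenyl]-7-hydroxy-4H-chromen-4-one
Conditions: BBr3 (8 equiv), CH2Cl2, −78 °C → rt; then H2O
Reagents that add atoms: none
Why: Lewis acid-mediated aryl methyl ether cleavage: bromide attacks the methyl of each boron-complexed methoxy group while the diaryl ether, the methyl ketone and the pyranone are inert; the step is placed here so that the anisyl methoxy, which must survive, is not yet in the molecule.

Step 6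
Reactants: 9 2-[4-(5-acetyl-2,4-dihydroxyphenoxy)phenyl]-7-hydroxy-4H-chromen-4-one; 10 4-methoxybenzaldehyde
Product: 11 2-[4-[2,4-dihydroxy-5-[(E)-3-(4-methoxyphenyl)prop-2-enoyl]phenoxy]phenyl]-7-hydroxy-4H-chromen-4-one
Conditions: KOH (aq. 50 %), EtOH, rt, under argon; then HCl (aq)
Reagents that add atoms: none
Why: Claisen–Schmidt condensation: 9 now holds the only enolisable ketone and 10 the only aldehyde, so no self-condensation is possible, and the existing pyranone should be shielded from hydroxide addition at C2 by its 7-phenoxide; E1cB dehydration gives the E-enone and no stereocentre.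

Step 7
Reactants: 11 2-[4-[2,4-dihydroxy-5-[(E)-3-(4-methoxyphenyl)prop-2-enoyl]phenoxy]phenyl]-7-hydroxy-4H-chromen-4-one
Product: 13 7-hydroxy-6-[4-(7-hydroxy-4-oxo-4H-chromen-2-yl)phenoxy]-2-(4-methoxyphenyl)-4H-chromen-4-one, via flavanone 12 (not isolated)
Conditions: I2 (10 mol %), DMSO, 130 °C
Reagents that add atoms: none
Why: Iodine-catalysed oxidative cyclisation in DMSO as in step 3: only the hydroxyl ortho to the enone carbonyl can add (6-endo oxa-Michael) to give racemic flavanone 12, which is dehydrogenated by α-iodination and HI loss, so the aryloxy group can only end up at C6; the preformed flavone is inert and the C2 stereocentre is erased.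

Step 8
Reactants: 13 7-hydroxy-6-[4-(7-hydroxy-4-oxo-4H-chromen-2-yl)phenoxy]-2-(4-methoxyphenyl)-4H-chromen-4-one
Product: 14 2-(4-methoxyphenyl)-4-oxo-6-[4-(4-oxo-7-pivaloyloxy-4H-chromen-2-yl)phenoxy]-4H-chromen-7-yl pivalate (5,5''-dideoxycryptomerin A 7,7''-dipivalate)
Conditions: PivCl (3 equiv), Et3N, DMAP (cat.), CH2Cl2, 0 °C → rt
Reagents that add atoms: pivaloyl chloride, CC(C)(C)C(=O)Cl
Why: DMAP-catalysed O-acylation (nucleophilic acyl substitution): the two 7-hydroxyls are the only nucleophiles left, and the hindered, electron-withdrawing pivalates should resist both acidolysis and oxidation in the next step.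

Step 9
Reactants: 14 5,5''-dideoxycryptomerin A 7,7''-dipivalate
Product: 16 5-hydroxy-6-[4-(5-hydroxy-4-oxo-7-pivaloyloxy-4H-chromen-2-yl)phenoxy]-2-(4-methoxyphenyl)-4-oxo-4H-chromen-7-yl pivalate (cryptomerin A 7,7''-dipivalate), via bis(trifluoroacetate) 15 (not isolated)
Conditions: [RuCl2(p-cymene)]2 (10 mol %), PhI(OCOCF3)2 (5 equiv), CF3CO2H/(CF3CO)2O, 80 °C; then H2O/THF, rt
Reagents that add atoms: [bis(trifluoroacetoxy)iodo]benzene, O=C(OI(OC(=O)C(F)(F)F)c1ccccc1)C(F)(F)F; trifluoroacetic acid, OC(=O)C(F)(F)F (solvent that exchanges with the carboxylate ligands; one trifluoroacetate oxygen per site stays in 16 as the 5-hydroxyl oxygen)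
Why: In CF3CO2H the chloride-bridged dimer should give a cationic divalent ruthenium trifluoroacetate that binds the C4 carbonyl oxygen of a chromone and cleaves the peri C5–H bond by carboxylate-assisted metalation, giving a five-membered ruthenacycle; oxidation by PhI(OCOCF3)2 to a tetravalent ruthenium trifluoroacetate and C–O reductive elimination deliver the C5 aryl trifluoroacetate and return divalent ruthenium, the cycle repeats at the second chromone to give 15, and aqueous work-up hydrolyses both trifluoroacetates to the hydrogen-bonded 5-hydroxyls of 16. The closest known reaction type is the ruthenium-catalysed, ketone-directed ortho C–H hydroxylation of aryl ketones, which is established at C5 of flavones and chromones with these reagents and is here run at two independent chromones in one molecule. No ring is closed and no stereocentre is created. The selectivity needed is C5 over C8, C3 and the ring B positions in each half: only C5–H can reach the carbonyl-bound metal through a five-membered chelate (C3–H would need a four-membered one, C8–H and the ring B hydrogens have no donor in range), and the pivalate carbonyls are weaker, hindered donors that could only form six-membered metallacycles. Over-oxidation should be held back because the chromones are protonated in CF3CO2H, the 7-oxygens are acylated and (CF3CO)2O keeps each new phenol masked as its trifluoroacetate until work-up, and the anhydrous acid also rules out Wessely–Moser isomerisation of the 6-aryloxy pattern. The C5–H of the acacetin half is flanked by the 6-aryloxy group, so this site should be the slower one and sets the catalyst and oxidant loading.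

Step 10
Reactants: 16 cryptomerin A 7,7''-dipivalate
Product: 17 cryptomerin A, 5,7-dihydroxy-6-[4-(5,7-dihydroxy-4-oxo-4H-chromen-2-yl)phenoxy]-2-(4-methoxyphenyl)-4H-chromen-4-one
Conditions: LiOH·H2O (6 equiv), THF/H2O, 0 °C → rt, under argon; then HCl (aq)
Reagents that add atoms: none
Why: Ester saponification (acyl–oxygen cleavage): pivalates of the acidic 7-hydroxychromone phenols are activated esters that hydroxide should cleave at room temperature, whereas the methyl ether, the diaryl ether and the phenoxide-deactivated pyranones are untouched; acidification returns the free phenols.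

Compound list
1 | 2,4-dimethoxyphenol | COc1ccc(O)c(OC)c1 | starting material
2 | 4-fluorobenzaldehyde | O=Cc1ccc(F)cc1 | starting material
3 | 4-(2,4-dimethoxyphenoxy)benzaldehyde | COc1ccc(Oc2ccc(C=O)cc2)c(OC)c1 | intermediate
4 | 2'-hydroxy-4'-methoxyacetophenone, 1-(2-hydroxy-4-methoxyphenyl)ethanone | CC(=O)c1ccc(OC)cc1O | starting material
5 | (E)-3-[4-(2,4-dimethoxyphenoxy)phenyl]-1-(2-hydroxy-4-methoxyphenyl)prop-2-en-1-one | COc1ccc(C(=O)/C=C/c2ccc(Oc3ccc(OC)cc3OC)cc2)c(O)c1 | intermediate
6 | racemic 2-[4-(2,4-dimethoxyphenoxy)phenyl]-7-methoxychroman-4-one (flavanone) | COc1ccc(Oc2ccc(C3CC(=O)c4ccc(OC)cc4O3)cc2)c(OC)c1 | intermediate (not isolated)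
7 | 2-[4-(2,4-dimethoxyphenoxy)phenyl]-7-methoxy-4H-chromen-4-one | COc1ccc(Oc2ccc(-c3cc(=O)c4ccc(OC)cc4o3)cc2)c(OC)c1 | intermediate
8 | 2-[4-(5-acetyl-2,4-dimethoxyphenoxy)phenyl]-7-methoxy-4H-chromen-4-one | CC(=O)c1cc(Oc2ccc(-c3cc(=O)c4ccc(OC)cc4o3)cc2)c(OC)cc1OC | intermediate
9 | 2-[4-(5-acetyl-2,4-dihydroxyphenoxy)phenyl]-7-hydroxy-4H-chromen-4-one | CC(=O)c1cc(Oc2ccc(-c3cc(=O)c4ccc(O)cc4o3)cc2)c(O)cc1O | intermediate
10 | 4-methoxybenzaldehyde | COc1ccc(C=O)cc1 | starting material
11 | 2-[4-[2,4-dihydroxy-5-[(E)-3-(4-methoxyphenyl)prop-2-enoyl]phenoxy]phenyl]-7-hydroxy-4H-chromen-4-one | COc1ccc(/C=C/C(=O)c2cc(Oc3ccc(-c4cc(=O)c5ccc(O)cc5o4)cc3)c(O)cc2O)cc1 | intermediate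
12 | racemic 7-hydroxy-6-[4-(7-hydroxy-4-oxo-4H-chromen-2-yl)phenoxy]-2-(4-methoxyphenyl)chroman-4-one (flavanone) | COc1ccc(C2CC(=O)c3cc(Oc4ccc(-c5cc(=O)c6ccc(O)cc6o5)cc4)c(O)cc3O2)cc1 | intermediate (not isolated)
13 | 7-hydroxy-6-[4-(7-hydroxy-4-oxo-4H-chromen-2-yl)phenoxy]-2-(4-methoxyphenyl)-4H-chromen-4-one | COc1ccc(-c2cc(=O)c3cc(Oc4ccc(-c5cc(=O)c6ccc(O)cc6o5)cc4)c(O)cc3o2)cc1 | intermediate
14 | 5,5''-dideoxycryptomerin A 7,7''-dipivalate | COc1ccc(-c2cc(=O)c3cc(Oc4ccc(-c5cc(=O)c6ccc(OC(=O)C(C)(C)C)cc6o5)cc4)c(OC(=O)C(C)(C)C)cc3o2)cc1 | intermediate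
15 | cryptomerin A 7,7''-dipivalate 5,5''-bis(trifluoroacetate) | COc1ccc(-c2cc(=O)c3c(OC(=O)C(F)(F)F)c(Oc4ccc(-c5cc(=O)c6c(OC(=O)C(F)(F)F)cc(OC(=O)C(C)(C)C)cc6o5)cc4)c(OC(=O)C(C)(C)C)cc3o2)cc1 | intermediate (not isolated)
16 | cryptomerin A 7,7''-dipivalate | COc1ccc(-c2cc(=O)c3c(O)c(Oc4ccc(-c5cc(=O)c6c(O)cc(OC(=O)C(C)(C)C)cc6o5)cc4)c(OC(=O)C(C)(C)C)cc3o2)cc1 | intermediate
17 | cryptomerin A | COc1ccc(-c2cc(=O)c3c(O)c(Oc4ccc(-c5cc(=O)c6c(O)cc(O)cc6o5)cc4)c(O)cc3o2)cc1 | target

Total step count: 10. Longest linear sequence: 10 steps (from 1 or 2 to 17); 4 and 10 enter as commercial building blocks.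

Steps most likely to fail

Step 9. The second C–H oxygenation, at the C5 position flanked by the 6-aryloxy group, may stall, and the trivalent iodine oxidant may degrade the electron-richer aryl ether rings before metalation occurs. The fallback replaces direct oxygenation by halogenation and substitution. It sets out from 14: carbonyl-directed peri C–H iodination of both chromones ([Cp*Rh(MeCN)3](SbF6)2 cat., N-iodosuccinimide, PivOH, 1,2-dichloroethane, 60 °C; the ketone-directed ortho-halogenation of aryl ketones by trivalent rhodium) should give the 5,5''-diiodo dipivalate F1. Copper-catalysed hydroxylation of the two aryl iodides (CuI, 1,10-phenanthroline, KOH, DMSO/H2O, 100 °C; then HCl) is assisted by the ortho carbonyl, and the hydroxide also saponifies both pivalates. This should give the target directly, so the route is rejoined at 17.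

Step 6. Enolisation of the methyl ketone may be slow in the triply deprotonated substrate, and prolonged contact with hydroxide may open the existing pyranone by addition at C2. The fallback builds the second flavone from an acid chloride instead of an aldehyde and needs neither hydroxide nor an oxidant. It sets out from 9: the lithium polyanion (LiN(SiMe3)2, 6 equiv, THF, −78 → −10 °C) is C-acylated with 4-methoxybenzoyl chloride (1 equiv) in a Baker–Venkataraman-type manifold to give the β-diketone 1-[2,4-dihydroxy-5-[4-(7-hydroxy-4-oxo-4H-chromen-2-yl)phenoxy]phenyl]-3-(4-methoxyphenyl)propane-1,3-dione F2. Acid cyclodehydration (AcOH, H2SO4 cat., 95 °C) through the only hydroxyl ortho to the diketone then gives the bisflavone, so the route is rejoined at 13 and steps 6 and 7 are by-passed.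

Step 3. Electrophilic iodination of the electron-rich dimethoxyphenoxy ring may drain the catalytic iodine and halt the dehydrogenation. The fallback separates ring closure from oxidation and uses no halogen. It sets out from 5, which is isomerised to flavanone 6 and isolated (NaOAc, EtOH, reflux; oxa-Michael addition). Aerobic α,β-dehydrogenation (Pd(OCOCF3)2 5 mol %, DMSO 10 mol %, O2 1 atm, AcOH, 80 °C; divalent palladium enolate, β-hydride elimination, reoxidation by O2) then returns to the route at 7. No compound beyond the list is made (F0).

Further compounds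
F1 | step 9 | 5,5''-diiodo-5,5''-dideoxycryptomerin A 7,7''-dipivalate | COc1ccc(-c2cc(=O)c3c(I)c(Oc4ccc(-c5cc(=O)c6c(I)cc(OC(=O)C(C)(C)C)cc6o5)cc4)c(OC(=O)C(C)(C)C)cc3o2)cc1
F2 | step 6 | 1-[2,4-dihydroxy-5-[4-(7-hydroxy-4-oxo-4H-chromen-2-yl)phenoxy]phenyl]-3-(4-methoxyphenyl)propane-1,3-dione | COc1ccc(C(=O)CC(=O)c2cc(Oc3ccc(-c4cc(=O)c5ccc(O)cc5o4)cc3)c(O)cc2O)cc1
F0 | step 3 | none | none
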